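**Retrosynthetic overview** (cembrane numbering: C1 carries the isopropyl group, C4 the CO2Me group, C7 the acetoxy group, C8 the methyl group and the lactone oxygen, C12 the lactone carbonyl C20)

- Sarcrassin D (28) comes from hydroxy lactone 27 by acetylation of the C7 alcohol.
- 27 comes from the acyclic seco compound 24 by cutting together the C10–C11 bond (ring CH2 to the vinylic CH of the lactone) and the O–C8 bond (lactone oxygen to the methyl-bearing carbon). 24 carries a (Z)-enol triflate of a tert-butyl ester (C11/C20) at one end and a 2-bromoethyl group (C9–C10) on a (7R,8R)-epoxide at the other.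
- Enabling feature: in the seven-membered ring O–C20(=O)–C12=C11–C10–C9–C8 the carbonyl is cis to C10 across C11=C12, and the C8–O bond is anti to the C7–O bond. This is the retron of an anti opening of a C7–C8 epoxide by the C20 carboxyl, so closing the 14-membered ring at C10–C11 puts the ester oxygen within a seven-atom reach of C8.
- 24 comes from a Horner–Wadsworth–Emmons union at C3=C4 of West enal 12 (3-methylbut-1-yne: hydroalumination–iodination, B-alkyl Suzuki coupling, formylation, enol triflation) and East phosphonate 23 (silylated but-3-yn-1-ol: carboalumination–oxirane opening, Shi epoxidation, phosphonoacetate alkylation).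
- Ring order: the epoxide (step 10) is the only ring before the key step; then, in one flask, the 14-membered carbocycle (Negishi ring closure) followed by the seven-membered lactone.

Key step: step 16

Remark: the C11=C12 geometry, which the SMILES leaves open, is taken as the only one the seven-membered ring allows (C20 cis to C10). TBS = tert-butyldimethylsilyl, Tf = trifluoromethanesulfonyl.

**West fragment**

Step 1
Reactants: 1 3-methylbut-1-yne
Product: 2 4-methylpent-2-yn-1-ol
Conditions: n-BuLi, THF, −78 °C; (CH2O)n, −78 °C → rt; aq. NH4Cl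
Reagents that add atoms: paraformaldehyde (as formaldehyde), C=O
Why: Addition of the lithium acetylide to formaldehyde (alkynylation of a carbonyl) gives the propargylic alcohol whose OH group directs the next step; no stereocentre is formed.

Step 2
Reactants: 2 4-methylpent-2-yn-1-ol
Product: 4 (Z)-3-iodo-4-methylpent-2-en-1-ol, via cyclic alkenylaluminate 3 (not isolated)
Conditions: NaAlH2(OCH2CH2OMe)2 (Red-Al), THF, 0 °C → rt; then I2, THF, −78 → 0 °C
Reagents that add atoms: iodine, II
Why: Hydroxyl-directed trans-hydroalumination of the propargylic alcohol places aluminium on the isopropyl-bearing carbon cis to the CH2O group, and iodinolysis with retention should give the (Z)-vinyl iodide as one alkene isomer, which fixes the later C1=C2 geometry.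

Step 3
Reactants: 4 (Z)-3-iodo-4-methylpent-2-en-1-ol
Product: 5 tert-butyl{[(2Z)-3-iodo-4-methylpent-2-en-1-yl]oxy}dimethylsilane
Conditions: TBSCl, imidazole, CH2Cl2, 0 °C → rt
Reagents that add atoms: tert-butyldimethylsilyl chloride, CC(C)(C)[Si](C)(C)Cl
Why: Silyl ether formation protects the primary allylic alcohol against the borane and amide-base chemistry that follows.

Step 4
Reactants: 6 tert-butyl but-3-enoate; 5 tert-butyl{[(2Z)-3-iodo-4-methylpent-2-en-1-yl]oxy}dimethylsilane
Product: 8 tert-butyl (5E)-7-[(tert-butyldimethylsilyl)oxy]-5-(propan-2-yl)hept-5-enoate, via alkylborane 7 (not isolated)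
Conditions: 6, 9-BBN, THF, 0 °C → rt; then 5, PdCl2(dppf) (5 mol %), AsPh3, Cs2CO3, DMF/THF/H2O, rt
Reagents that add atoms: none
Why: Anti-Markovnikov hydroboration of the terminal alkene followed by B-alkyl Suzuki–Miyaura coupling proceeds with retention at the vinyl iodide, so the new CH2 chain ends up cis to the CH2O carbon as C1=C2 of the target requires.

Step 5
Reactants: 8 tert-butyl (5E)-7-[(tert-butyldimethylsilyl)oxy]-5-(propan-2-yl)hept-5-enoate
Product: 9 tert-butyl (5E)-7-[(tert-butyldimethylsilyl)oxy]-2-formyl-5-(propan-2-yl)hept-5-enoate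
Conditions: LiN(iPr)2, THF, −78 °C; HCO2Et, −78 → 0 °C; aq. NH4Cl
Reagents that add atoms: ethyl formate, CCOC=O
Why: Crossed Claisen condensation (formylation) of the lithium ester enolate with ethyl formate introduces the future C11 carbon at the only enolisable position; the new α-centre is left uncontrolled because it is lost on enolisation in step 6.

Step 6
Reactants: 9 tert-butyl (5E)-7-[(tert-butyldimethylsilyl)oxy]-2-formyl-5-(propan-2-yl)hept-5-enoate
Product: 10 tert-butyl (2Z,5E)-7-[(tert-butyldimethylsilyl)oxy]-5-(propan-2-yl)-2-{[(trifluoromethanesulfonyl)oxy]methylidene}hept-5-enoate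
Conditions: LiN(SiMe3)2, toluene, −78 °C; Tf2O, −78 → −20 °C
Reagents that add atoms: trifluoromethanesulfonic anhydride, O=S(=O)(OS(=O)(=O)C(F)(F)F)C(F)(F)F
Why: O-Sulfonylation of the lithium-chelated enolate of the β-oxo ester (enol triflate formation) should give the (Z)-triflate, because the chelate holds the enolate oxygen cis to the ester carbonyl, which is the geometry the lactone ring later demands.

Step 7
Reactants: 10 tert-butyl (2Z,5E)-7-[(tert-butyldimethylsilyl)oxy]-5-(propan-2-yl)-2-{[(trifluoromethanesulfonyl)oxy]methylidene}hept-5-enoate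
Product: 11 tert-butyl (2Z,5E)-7-hydroxy-5-(propan-2-yl)-2-{[(trifluoromethanesulfonyl)oxy]methylidene}hept-5-enoate
Conditions: HF·pyridine, pyridine, THF, 0 °C → rt
Reagents that add atoms: none
Why: Buffered fluoride cleavage of the primary silyl ether (desilylation) should leave the enol triflate and the tert-butyl ester untouched.

Step 8
Reactants: 11 tert-butyl (2Z,5E)-7-hydroxy-5-(propan-2-yl)-2-{[(trifluoromethanesulfonyl)oxy]methylidene}hept-5-enoate
Product: 12 tert-butyl (2Z,5E)-7-oxo-5-(propan-2-yl)-2-{[(trifluoromethanesulfonyl)oxy]methylidene}hept-5-enoate (West fragment)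
Conditions: MnO2, CH2Cl2, rt
Reagents that add atoms: none
Why: Allylic oxidation with activated MnO2 is selective for the allylic alcohol and should give the enal without change of either alkene geometry.

**East fragment**

Step 9
Reactants: 13 tert-butyl(but-3-yn-1-yloxy)dimethylsilane; 14 oxirane
Product: 17 (3E)-6-[(tert-butyldimethylsilyl)oxy]-4-methylhex-3-en-1-ol, via alkenylalane 15 (not isolated), via lithium alkenylaluminate 16 (not isolated)
Conditions: Me3Al, Cp2ZrCl2 (25 mol %), CH2Cl2, 0 °C → rt; hexane/THF, n-BuLi, −78 → 0 °C; 14, 0 °C → rt; aq. NH4Cl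
Reagents that add atoms: trimethylaluminium, C[Al](C)C
Why: Zirconium-catalysed syn-carboalumination (Negishi carboalumination) adds methyl and aluminium cis across the terminal alkyne, and alkenyl transfer from the derived aluminate to oxirane with retention should give the (E)-trisubstituted alkene of the future C7–C8 epoxide as one isomer.

Step 10
Reactants: 17 (3E)-6-[(tert-butyldimethylsilyl)oxy]-4-methylhex-3-en-1-ol
Product: 18 2-[(2R,3R)-3-{2-[(tert-butyldimethylsilyl)oxy]ethyl}-3-methyloxiran-2-yl]ethan-1-ol
Conditions: D-fructose-derived Shi ketone (30 mol %), Oxone (2KHSO5·KHSO4·K2SO4), K2CO3, Bu4NHSO4, MeCN/CH2(OMe)2/aq. Na2B4O7 buffer, 0 °C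
Reagents that add atoms: Oxone (active component potassium peroxymonosulfate), [K+].[O-]S(=O)(=O)OO
Why: Shi asymmetric epoxidation by the dioxirane of the D-fructose-derived ketone should deliver oxygen to one face of the (E)-trisubstituted alkene through the spiro transition state, setting both epoxide carbons as (R,R) under reagent control.

Step 11
Reactants: 18 2-[(2R,3R)-3-{2-[(tert-butyldimethylsilyl)oxy]ethyl}-3-methyloxiran-2-yl]ethan-1-ol
Product: 19 tert-butyl{2-[(2R,3R)-3-(2-iodoethyl)-2-methyloxiran-2-yl]ethoxy}dimethylsilane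
Conditions: I2, PPh3, imidazole, CH2Cl2, 0 °C
Reagents that add atoms: iodine, II
Why: Appel-type iodination of the primary alcohol under imidazole buffering should spare the acid-sensitive epoxide and the silyl ether and does not touch the stereocentres.

Step 12
Reactants: 20 trimethyl phosphonoacetate; 19 tert-butyl{2-[(2R,3R)-3-(2-iodoethyl)-2-methyloxiran-2-yl]ethoxy}dimethylsilane
Product: 21 methyl 4-[(2R,3R)-3-{2-[(tert-butyldimethylsilyl)oxy]ethyl}-3-methyloxiran-2-yl]-2-(dimethoxyphosphoryl)butanoate
Conditions: 20 (excess), NaH, DMF, 0 °C; then 19, 50 °C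
Reagents that add atoms: none
Why: C-Alkylation of the sodium phosphonoacetate with the primary iodide (enolate alkylation) installs C4 with its ester; the phosphonate-bearing centre forms as both epimers and is destroyed in step 15.

Step 13
Reactants: 21 methyl 4-[(2R,3R)-3-{2-[(tert-butyldimethylsilyl)oxy]ethyl}-3-methyloxiran-2-yl]-2-(dimethoxyphosphoryl)butanoate
Product: 22 methyl 2-(dimethoxyphosphoryl)-4-[(2R,3R)-3-(2-hydroxyethyl)-3-methyloxiran-2-yl]butanoate
Conditions: Bu4NF, AcOH, THF, 0 °C → rt
Reagents that add atoms: none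
Why: Acetic-acid-buffered fluoride desilylation should free the primary alcohol without opening the epoxide.

Step 14
Reactants: 22 methyl 2-(dimethoxyphosphoryl)-4-[(2R,3R)-3-(2-hydroxyethyl)-3-methyloxiran-2-yl]butanoate
Product: 23 methyl 4-[(2R,3R)-3-(2-bromoethyl)-3-methyloxiran-2-yl]-2-(dimethoxyphosphoryl)butanoate (East fragment)
Conditions: CBr4, PPh3, 2,6-lutidine, CH2Cl2, 0 °C
Reagents that add atoms: carbon tetrabromide, BrC(Br)(Br)Br
Why: Appel bromination under neutral conditions converts the primary alcohol into the bromide that will carry zinc in the key step and is compatible with epoxide and phosphonate.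

**Union, key step and end game**

Step 15
Reactants: 23 methyl 4-[(2R,3R)-3-(2-bromoethyl)-3-methyloxiran-2-yl]-2-(dimethoxyphosphoryl)butanoate; 12 tert-butyl (2Z,5E)-7-oxo-5-(propan-2-yl)-2-{[(trifluoromethanesulfonyl)oxy]methylidene}hept-5-enoate
Product: 24 1-tert-butyl 9-methyl (2Z,5E,7E)-8-{2-[(2R,3R)-3-(2-bromoethyl)-3-methyloxiran-2-yl]ethyl}-5-(propan-2-yl)-2-{[(trifluoromethanesulfonyl)oxy]methylidene}nona-5,7-dienedioate (seco compound)
Conditions: 23, NaH, THF, 0 °C; then 12, −20 → 0 °C
Reagents that add atoms: none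
Why: Horner–Wadsworth–Emmons olefination of the enal with the α-alkyl phosphonoacetate anion should favour the (E)-trisubstituted enoate (ester trans to C2) through the more stable anti oxaphosphetane, joining the fragments at C3=C4 while the aldehyde reacts faster than bromide or enol triflate.

Step 16
Reactants: 24 seco compound (bromide, epoxide, (Z)-enol triflate, tert-butyl ester)
Product: 27 7-O-deacetylsarcrassin D (hydroxy lactone), via alkylzinc bromide 25 (not isolated), via macrocyclic epoxy ester 26 (not isolated)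
Conditions: Rieke zinc (activated Zn powder), THF, 25 °C; syringe-pump addition to PdCl2(dppf) (10 mol %), THF/toluene, 55 °C, 2 mM; then BF3·OEt2, −40 → 0 °C; aq. NaHCO3
Reagents that add atoms: none
Why: Zinc inserts into the primary C–Br bond only (the enol triflate is inert to zinc without palladium); zerovalent palladium then adds to the vinylic C–OTf bond, and intramolecular transmetalation and reductive elimination with retention of alkene geometry close the 14-membered carbocycle at C10–C11, an end-to-end ring closure kept ahead of oligomerisation by slow addition at high dilution. The closest known reaction types are the Negishi coupling of functionalised primary alkylzinc halides with enol triflates and the Lewis-acid-promoted lactonisation of epoxy tert-butyl esters with loss of 2-methylpropene, the laboratory counterpart of the presumed biosynthetic carboxyl-on-epoxide closure. Because the coupling keeps the (Z) geometry, the tert-butyl ester carbonyl ends up cis to C10 and seven atoms from C8, so that once the epoxide is activated (by the zinc triflate salt released in the coupling and by BF3·OEt2) its oxygen opens the epoxide in a 7-exo-tet mode at the tertiary carbon and the resulting dialkoxycarbenium ion sheds the tert-butyl group. C8 is set as (S) by stereospecific inversion of the (R)-epoxide carbon, while C7 keeps its C–O bond and its (R) configuration, so both stereocentres derive from the Shi epoxidation. The step needs chemoselective metalation (C–Br before C–OTf), ring closure over dimerisation (dilution, and a chain stiffened by three alkenes and the epoxide), and opening at C8 and not at C7, which the better cation-stabilising tertiary carbon and the seven- versus eight-membered ring size should secure.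

Step 17
Reactants: 27 7-O-deacetylsarcrassin D
Product: 28 sarcrassin D
Conditions: Ac2O, DMAP, Et3N, CH2Cl2, 0 °C → rt
Reagents that add atoms: acetic anhydride, CC(=O)OC(C)=O
Why: DMAP-catalysed acylation (esterification) of the secondary C7 alcohol with acetic anhydride should complete the target with retention at C7 and without acyl migration if run cold and briefly.

**Compound list**

1 | 3-methylbut-1-yne | CC(C)C#C | starting material
2 | 4-methylpent-2-yn-1-ol | CC(C)C#CCO | intermediate
3 | sodium 2,2-bis(2-methoxyethoxy)-3-(propan-2-yl)-2,5-dihydro-1,2-oxaluminol-2-uide (cyclic alkenylaluminate, not isolated) | [Na+].CC(C)C1=CCO[Al-]1(OCCOC)OCCOC | intermediate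
4 | (Z)-3-iodo-4-methylpent-2-en-1-ol | CC(C)C(/I)=C/CO | intermediate
5 | tert-butyl{[(2Z)-3-iodo-4-methylpent-2-en-1-yl]oxy}dimethylsilane | CC(C)C(/I)=C/CO[Si](C)(C)C(C)(C)C | intermediate
6 | tert-butyl but-3-enoate | C=CCC(=O)OC(C)(C)C | starting material
7 | tert-butyl 4-(9-borabicyclo[3.3.1]nonan-9-yl)butanoate (alkylborane, not isolated) | CC(C)(C)OC(=O)CCCB1C2CCCC1CCC2 | intermediate
8 | tert-butyl (5E)-7-[(tert-butyldimethylsilyl)oxy]-5-(propan-2-yl)hept-5-enoate | CC(C)(C)OC(=O)CCC/C(C(C)C)=C\CO[Si](C)(C)C(C)(C)C | intermediate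
9 | tert-butyl (5E)-7-[(tert-butyldimethylsilyl)oxy]-2-formyl-5-(propan-2-yl)hept-5-enoate (both C2 epimers, in equilibrium with the enol) | CC(C)(C)OC(=O)C(C=O)CC/C(C(C)C)=C\CO[Si](C)(C)C(C)(C)C | intermediate
10 | tert-butyl (2Z,5E)-7-[(tert-butyldimethylsilyl)oxy]-5-(propan-2-yl)-2-{[(trifluoromethanesulfonyl)oxy]methylidene}hept-5-enoate | CC(C)(C)OC(=O)/C(=C\OS(=O)(=O)C(F)(F)F)CC/C(C(C)C)=C\CO[Si](C)(C)C(C)(C)C | intermediate
11 | tert-butyl (2Z,5E)-7-hydroxy-5-(propan-2-yl)-2-{[(trifluoromethanesulfonyl)oxy]methylidene}hept-5-enoate | CC(C)(C)OC(=O)/C(=C\OS(=O)(=O)C(F)(F)F)CC/C(C(C)C)=C\CO | intermediate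
12 | tert-butyl (2Z,5E)-7-oxo-5-(propan-2-yl)-2-{[(trifluoromethanesulfonyl)oxy]methylidene}hept-5-enoate (West fragment) | CC(C)(C)OC(=O)/C(=C\OS(=O)(=O)C(F)(F)F)CC/C(C(C)C)=C\C=O | intermediate
13 | tert-butyl(but-3-yn-1-yloxy)dimethylsilane | C#CCCO[Si](C)(C)C(C)(C)C | starting material
14 | oxirane | C1CO1 | starting material
15 | {(1E)-4-[(tert-butyldimethylsilyl)oxy]-2-methylbut-1-en-1-yl}dimethylalane (not isolated) | C[Al](C)/C=C(\C)CCO[Si](C)(C)C(C)(C)C | intermediate
16 | lithium butyl{(1E)-4-[(tert-butyldimethylsilyl)oxy]-2-methylbut-1-en-1-yl}dimethylaluminate (not isolated) | [Li+].CCCC[Al-](C)(C)/C=C(\C)CCO[Si](C)(C)C(C)(C)C | intermediate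
17 | (3E)-6-[(tert-butyldimethylsilyl)oxy]-4-methylhex-3-en-1-ol | OCC/C=C(\C)CCO[Si](C)(C)C(C)(C)C | intermediate
18 | 2-[(2R,3R)-3-{2-[(tert-butyldimethylsilyl)oxy]ethyl}-3-methyloxiran-2-yl]ethan-1-ol | OCC[C@H]1O[C@]1(C)CCO[Si](C)(C)C(C)(C)C | intermediate
19 | tert-butyl{2-[(2R,3R)-3-(2-iodoethyl)-2-methyloxiran-2-yl]ethoxy}dimethylsilane | ICC[C@H]1O[C@]1(C)CCO[Si](C)(C)C(C)(C)C | intermediate
20 | trimethyl phosphonoacetate | COC(=O)CP(=O)(OC)OC | starting material
21 | methyl 4-[(2R,3R)-3-{2-[(tert-butyldimethylsilyl)oxy]ethyl}-3-methyloxiran-2-yl]-2-(dimethoxyphosphoryl)butanoate (both C2 epimers) | COC(=O)C(CC[C@H]1O[C@]1(C)CCO[Si](C)(C)C(C)(C)C)P(=O)(OC)OC | intermediate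
22 | methyl 2-(dimethoxyphosphoryl)-4-[(2R,3R)-3-(2-hydroxyethyl)-3-methyloxiran-2-yl]butanoate | COC(=O)C(CC[C@H]1O[C@]1(C)CCO)P(=O)(OC)OC | intermediate
23 | methyl 4-[(2R,3R)-3-(2-bromoethyl)-3-methyloxiran-2-yl]-2-(dimethoxyphosphoryl)butanoate (East fragment) | COC(=O)C(CC[C@H]1O[C@]1(C)CCBr)P(=O)(OC)OC | intermediate
24 | 1-tert-butyl 9-methyl (2Z,5E,7E)-8-{2-[(2R,3R)-3-(2-bromoethyl)-3-methyloxiran-2-yl]ethyl}-5-(propan-2-yl)-2-{[(trifluoromethanesulfonyl)oxy]methylidene}nona-5,7-dienedioate (seco compound) | COC(=O)/C(CC[C@H]1O[C@]1(C)CCBr)=C/C=C(/C(C)C)CC/C(=C/OS(=O)(=O)C(F)(F)F)C(=O)OC(C)(C)C | intermediate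
25 | alkylzinc bromide of 24 (C–Br replaced by C–ZnBr, not isolated) | COC(=O)/C(CC[C@H]1O[C@]1(C)CC[Zn]Br)=C/C=C(/C(C)C)CC/C(=C/OS(=O)(=O)C(F)(F)F)C(=O)OC(C)(C)C | intermediate
26 | 20-tert-butyl 18-methyl (1E,3E,11Z,7R,8R)-7,8-epoxycembra-1,3,11-triene-18,20-dioate (14-membered carbocycle, not isolated) | COC(=O)/C1=C/C=C(/C(C)C)CC/C(=C/CC[C@@]2(C)O[C@@H]2CC1)C(=O)OC(C)(C)C | intermediate
27 | 7-O-deacetylsarcrassin D: methyl (1E,3E,7R,8S)-7-hydroxy-20-oxo-8,20-epoxycembra-1,3,11-trien-18-oate (seven-membered lactone C20 to O–C8) | COC(=O)/C1=C/C=C(/C(C)C)CCC2=CCC[C@](C)(OC2=O)[C@H](O)CC1 | intermediate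
28 | sarcrassin D, the (7R,8S) 7-acetate of 27 | COC(=O)/C1=C/C=C(/C(C)C)CCC2=CCC[C@](C)(OC2=O)[C@H](OC(C)=O)CC1 | target

**Step count**

Total: 17 steps. Longest linear sequence: 11 steps (steps 1–8, then 15–17).

**Three steps most likely to fail**

Step 16. What may go wrong: coupling between two chains, or protonolysis of the C–Zn bond, outruns the ring closure; or the epoxide is opened by bromide, or rearranges by hydride shift, before the ester oxygen reaches C8. The fallback forms the rings in the opposite order and closes the macrocycle by olefination instead of cross-coupling. It sets out from enol triflate 10 and bromo phosphonate 23. The zinc reagent made from 23 with Rieke zinc would be coupled with 10 under PdCl2(dppf) at normal concentration and the mixture treated with BF3·OEt2 as in step 16, which should give the seven-membered hydroxy lactone phosphonate F1 with the (7R,8S) centres in place. HF·pyridine would free the allylic alcohol to give diol phosphonate F2, and MnO2 should oxidise only the allylic alcohol to enal phosphonate F3. An intramolecular Horner–Wadsworth–Emmons reaction under Masamune–Roush conditions (LiCl, DBU, MeCN, high dilution) would then close the 14-membered ring at C3=C4 and come back to the route at 27.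

Step 6. What may go wrong: the enolate is sulfonylated from its non-chelated form, so that control of the alkene geometry is lost, or the formyl group is cleaved by retro-Claisen attack. The fallback uses a sulfonyl transfer from a sulfonylammonium reagent to the lithium-hydroxide-chelated enolate and carries a different, more robust electrophile through the route. It is a limited change of approach: it still relies on lithium chelation for the (Z) geometry, and no stereospecific alternative that rejoins the route was found. It sets out from 9. TsCl, N-methylimidazole and LiOH should give (Z)-enol tosylate F4; HF·pyridine would give allylic alcohol F5 and MnO2 enal F6. Horner–Wadsworth–Emmons union with 23 as in step 15 would give seco tosylate F7. Zinc insertion, ring closure with Pd(OAc)2/XPhos in place of PdCl2(dppf), and BF3·OEt2 as in step 16 would come back to the route at 27.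

Step 15. What may go wrong: the two oxaphosphetane pathways are not well differentiated, so that the (Z)-enoate forms beside the (E)-isomer; or the phosphonate carbanion attacks the enol triflate by addition–elimination or displaces bromide. The fallback uses a non-basic stabilised phosphorane and introduces the bromide after the union. It sets out from iodide 19. Two equivalents of Ph3P=CHCO2Me (MeCN, reflux; alkylation then transylidation) should give phosphorane F8, and a Wittig reaction with 12 (toluene, 60 °C) the seco silyl ether F9. Bu4NF/AcOH would give seco alcohol F10, and CBr4/PPh3 would come back to the route at 24.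

**Further compounds**

F1 | step 16 | methyl (5R)-5-[(2S)-6-{(3E)-5-[(tert-butyldimethylsilyl)oxy]-3-(propan-2-yl)pent-3-en-1-yl}-2-methyl-7-oxo-2,3,4,7-tetrahydrooxepin-2-yl]-2-(dimethoxyphosphoryl)-5-hydroxypentanoate (hydroxy lactone phosphonate) | COC(=O)C(CC[C@@H](O)[C@]1(C)CCC=C(CC/C(C(C)C)=C\CO[Si](C)(C)C(C)(C)C)C(=O)O1)P(=O)(OC)OC
F2 | step 16 | diol phosphonate (F1 without the silyl group) | COC(=O)C(CC[C@@H](O)[C@]1(C)CCC=C(CC/C(C(C)C)=C\CO)C(=O)O1)P(=O)(OC)OC
F3 | step 16 | enal phosphonate (allylic alcohol of F2 oxidised to the aldehyde) | COC(=O)C(CC[C@@H](O)[C@]1(C)CCC=C(CC/C(C(C)C)=C\C=O)C(=O)O1)P(=O)(OC)OC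
F4 | step 6 | tert-butyl (2Z,5E)-7-[(tert-butyldimethylsilyl)oxy]-2-{[(4-methylbenzenesulfonyl)oxy]methylidene}-5-(propan-2-yl)hept-5-enoate ((Z)-enol tosylate) | CC(C)(C)OC(=O)/C(=C\OS(=O)(=O)c1ccc(C)cc1)CC/C(C(C)C)=C\CO[Si](C)(C)C(C)(C)C
F5 | step 6 | tert-butyl (2Z,5E)-7-hydroxy-2-{[(4-methylbenzenesulfonyl)oxy]methylidene}-5-(propan-2-yl)hept-5-enoate (allylic alcohol) | CC(C)(C)OC(=O)/C(=C\OS(=O)(=O)c1ccc(C)cc1)CC/C(C(C)C)=C\CO
F6 | step 6 | tert-butyl (2Z,5E)-2-{[(4-methylbenzenesulfonyl)oxy]methylidene}-7-oxo-5-(propan-2-yl)hept-5-enoate (enal) | CC(C)(C)OC(=O)/C(=C\OS(=O)(=O)c1ccc(C)cc1)CC/C(C(C)C)=C\C=O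
F7 | step 6 | seco tosylate (24 with OTs in place of OTf) | COC(=O)/C(CC[C@H]1O[C@]1(C)CCBr)=C/C=C(/C(C)C)CC/C(=C/OS(=O)(=O)c1ccc(C)cc1)C(=O)OC(C)(C)C
F8 | step 15 | methyl 4-[(2R,3R)-3-{2-[(tert-butyldimethylsilyl)oxy]ethyl}-3-methyloxiran-2-yl]-2-(triphenyl-λ5-phosphanylidene)butanoate (phosphorane) | COC(=O)C(CC[C@H]1O[C@]1(C)CCO[Si](C)(C)C(C)(C)C)=P(c1ccccc1)(c1ccccc1)c1ccccc1
F9 | step 15 | seco silyl ether (24 with CH2OTBS in place of CH2Br) | COC(=O)/C(CC[C@H]1O[C@]1(C)CCO[Si](C)(C)C(C)(C)C)=C/C=C(/C(C)C)CC/C(=C/OS(=O)(=O)C(F)(F)F)C(=O)OC(C)(C)C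
F10 | step 15 | seco alcohol (24 with CH2OH in place of CH2Br) | COC(=O)/C(CC[C@H]1O[C@]1(C)CCO)=C/C=C(/C(C)C)CC/C(=C/OS(=O)(=O)C(F)(F)F)C(=O)OC(C)(C)C
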